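**The books.** Elm, cedar and larch are the runs we have, and east and south are the flasks we must forecast.

| flask | free monomer | initiator | remark | time |
|---|---|---|---|---|
| elm | 0.33 M | 6.7 mol% | run made earlier |  |
| cedar | 0.33 M | 15 mol% | run made earlier |  |
| larch | 0.66 M | 10 mol% | run made earlier |  |
| east | 0.33 M | 10 mol% |  | 2.0 h |
| south | 0.33 M | 10 mol% |  | 0.50 h |

| run | time / min | monomer in chains / % | free monomer / % |
|---|---|---|---|
| elm | 12.0 | 10.3 | 81.3 |
| elm | 25.0 | 19.6 | 65.4 |
| elm | 40.0 | 26.6 | 53.4 |
| elm | 50.0 | 33.0 | 44.8 |
| elm | 60.0 | 33.6 | 36.6 |
| elm | 80.0 | 40.5 | 29.5 |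
| cedar | 5.00 | 11.9 | 84.8 |
| cedar | 15.0 | 27.1 | 64.5 |
| cedar | 25.0 | 38.3 | 49.3 |
| cedar | 40.0 | 50.4 | 33.9 |
| cedar | 60.0 | 61.3 | 17.6 |
| cedar | 80.0 | 66.0 | 10.1 |
| larch | 6.00 | 14.3 | 79.5 |
| larch | 20.0 | 39.9 | 51.1 |
| larch | 30.0 | 50.3 | 36.3 |
| larch | 50.0 | 65.1 | 17.7 |
| larch | 80.0 | 73.9 | 6.3 |

(scatter of a reading: 1 percentage point)

- which of the two ends with the longer chains by the average number of monomer units in a chain (chains begun, living or dead) ("neither" if they lie within 10%) (east / south / neither)
- average number of monomer units in a chain (chains begun, living or dead) at the end, east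
- average number of monomer units in a chain (chains begun, living or dead) at the end, south

- the average divides the monomer in chains by the number of chains begun, living and dead together
- the earlier runs do not show the number of chains; that part of a forecast is a guess

Elm's ledger at 80.0 min reads 29.5% of the free monomer left and 40.5% in chains, so 30.0% went to a side loss. A reacting molecule therefore meets a fork: chain or side loss.

**The fork.** Take the last row of each run and divide its odds, chains over side loss, by the initiator concentration charged. Elm gives 61.1 /M, cedar 55.8 /M and larch 56.6 /M. Their mean is 57.8 /M, our fork constant, a selectivity factor: the odds of chain over side loss per mole per litre of initiator. Reading each last row as one exponential decay, and multiplying its decay constant by the side share, gives a mean side rate of 0.00714 /min.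

**East and south.** Both flasks have odds of 1.91. East's ledger closes at 8.29% left, 60.2% in chains and 31.5% lost. South's has 53.7% left and 30.4% in chains. We guess one chain per initiator, so dividing chains by the loading gives 3.04 units for south and 6.02 for east, about twice south's figure.

The forecast named east, with 6.1 and 3.1 units by “Guessing one chain per initiator”, each slightly above ours.

**The result.**

    free monomer + living end → monomer in chains + living end, rate k1*[living end]*[free monomer] (k = 0.00650 /M/s)
    free monomer → uncatalysed product (k = 1.20 × 10⁻⁴ /s)
    free monomer + initiator → living end + monomer in chains (k = 0.00950 /M/s)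

East reaches 5.97 units and south 3.19, so east ends longer. At 2.00 h, east holds 0.0258% of its initiator and 0.0330 M of living ends. Splitting east's remaining 8.67% of free monomer at our odds gives a final length of 6.54, and east left for 20.0 h stands at 6.53.

**A leaner flask.** A neighbour flask is east with 2.5 mol% of initiator in place of 10 mol%. Its odds are 0.477, below one, so our ledger gives the side loss the larger entry, with 23.2% in chains and 9.28 units. The neighbour flask gives 22.7% in chains, 48.9% as uncatalysed product and 9.06 units.

The runs were computed for an exercise; the scatter is artificial.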